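**Assumption:** the SMILES holds no stereocentre or stereogenic double bond, so Peruvinide C is achiral and the route needs no stereocontrol.

## Retrosynthetic overview
1. Cut the depside ester C(acyl)–O(aryl) bond of 16. This gives divaricatinic acid 6 and unprotected 5-pentylpyrogallol 11. An in-flask phenylboronate clamp over two neighbouring oxygens of 11 fixes the site (terminal O) and limits the reaction to mono-acylation.
2. Acid 6 comes from chelation-controlled 2-O-demethylation of 4, and 4 comes from lateral ethylation of 2,4-dimethoxy-6-methylbenzoic acid 1.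
3. Triol 11 comes from BBr3 demethylation of 9, and 9 comes from Kumada coupling of bromide 7 with pentyl Grignard 8.
4. No carbocycle is built, because both benzene rings are bought. Only transient boracycles (5, 10, 13, 15) form, and each is opened again.

## Route

Step 1
Reactants: 1 2,4-dimethoxy-6-methylbenzoic acid; 2 iodoethane
Product: 4 2,4-dimethoxy-6-propylbenzoic acid, via dilithio dianion 3 (not isolated)
Conditions: LDA (commercial solution, 2.2 equiv), THF, −78 → −20 °C; 2 (1.3 equiv), −78 °C → rt; then 1 M HCl
Reagents that add atoms: iodoethane (2), CCI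
Why: Lateral (benzylic) lithiation of an o-toluic acid followed by SN2 alkylation; the lithium carboxylate directs and stabilises the benzylic carbanion, which is the only carbon nucleophile present and takes up one ethyl group, and no stereocentre is formed.

Step 2
Reactants: 4 2,4-dimethoxy-6-propylbenzoic acid
Product: 6 divaricatinic acid (2-hydroxy-4-methoxy-6-propylbenzoic acid), via chloroboron chelate 5 (not isolated)
Conditions: BCl3 (1 M in CH2Cl2, 2.2 equiv), CH2Cl2, −78 → 0 °C, 2 h; then ice-water
Reagents that add atoms: none
Why: Chelation-controlled BCl3 aryl methyl ether cleavage; boron bridges the carboxyl oxygen and the ortho methoxy oxygen in a six-membered chelate, so chloride removes only that methyl group, while the 4-OMe cannot chelate and survives at or below 0 °C.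

Step 3
Reactants: 7 5-bromo-1,2,3-trimethoxybenzene; 8 n-pentylmagnesium bromide
Product: 9 1,2,3-trimethoxy-5-pentylbenzene
Conditions: NiCl2(dppp) (2 mol %), 8 (1.3 equiv), Et2O/THF, 0 °C → reflux, 6 h
Reagents that add atoms: n-pentylmagnesium bromide (8), CCCCC[Mg]Br
Why: Kumada–Tamao–Corriu cross-coupling; the chelating dppp ligand makes reductive elimination faster than β-hydride elimination for a primary alkyl group and does not activate the aryl–OMe bonds.

Step 4
Reactants: 9 1,2,3-trimethoxy-5-pentylbenzene
Product: 11 5-pentylbenzene-1,2,3-triol (5-pentylpyrogallol), via bromoboron aryl borate 10 (not isolated)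
Conditions: BBr3 (3.5 equiv), CH2Cl2, −78 °C → rt, 12 h; then degassed ice-water, Ar
Reagents that add atoms: none
Why: Exhaustive BBr3 aryl methyl ether cleavage; the alkyl chain is inert, and an acidic, oxygen-free work-up keeps the electron-rich triol from oxidising.

Step 5
Reactants: 6 divaricatinic acid; 11 5-pentylbenzene-1,2,3-triol; 12 phenylboronic acid
Product: 16 Peruvinide C, via boronate phenol 13 (not isolated), via O-acylisourea 14 (not isolated), via boronate-masked depside 15 (not isolated)
Conditions: 11 + 12 (1.0 equiv each), 4 Å MS, PhMe, rt, 1 h; then 6 (1.0 equiv), DCC (1.1 equiv), 0 °C → rt, 16 h; then pinacol (1.2 equiv), rt, 1 h; Ar; filter, chromatography on acid-washed silica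
Reagents that add atoms: none
Why: Proposed new method: a stoichiometric arylboronic acid serves as a traceless in-flask template for the site-selective mono-O-acylation of an unprotected pyrogallol by an unprotected salicylic acid; PhB(OH)2 condenses only with a vicinal O,O pair to give a five-membered benzodioxaborole (the two possible pairs are equivalent by symmetry), so in 13 the central and one terminal oxygen are poorly nucleophilic B–O–aryl oxygens whose lone pairs feed the empty boron orbital, and the one free terminal OH attacks the carbodiimide-activated acid 14 (whose own 2-OH is switched off by its hydrogen bond to the carbonyl), which excludes central-O acylation, bis-acylation and, while boron stays on, O-to-O acyl migration; the bis(aryloxy) chelate should be favoured over the mixed-anhydride-type salicylate chelate, so 6 should not strip the boron, and neutral exchange with pinacol then frees the catechol without base; the closest known reaction types are transient boronic ester masking of cis-diols for site-selective acylation of sugars, borate-masked mono-O-alkylation of gallates, carbodiimide (Steglich-type) depside coupling of free 2-hydroxybenzoic acids, and catechol-to-pinacol boronate exchange.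

## Compound list
1 | 2,4-dimethoxy-6-methylbenzoic acid | Cc1cc(OC)cc(OC)c1C(=O)O | starting material
2 | iodoethane | CCI | starting material
3 | dilithio dianion of 1 (lithium 2-(lithiomethyl)-4,6-dimethoxybenzoate, not isolated) | [Li+].[Li+].[CH2-]c1cc(OC)cc(OC)c1C(=O)[O-] | intermediate
4 | 2,4-dimethoxy-6-propylbenzoic acid | CCCc1cc(OC)cc(OC)c1C(=O)O | intermediate
5 | 2-chloro-7-methoxy-5-propyl-4H-1,3,2-benzodioxaborin-4-one (chloroboron chelate, not isolated) | CCCc1cc(OC)cc2OB(Cl)OC(=O)c12 | intermediate
6 | divaricatinic acid (2-hydroxy-4-methoxy-6-propylbenzoic acid) | CCCc1cc(OC)cc(O)c1C(=O)O | intermediate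
7 | 5-bromo-1,2,3-trimethoxybenzene | COc1cc(Br)cc(OC)c1OC | starting material
8 | n-pentylmagnesium bromide | CCCCC[Mg]Br | starting material
9 | 1,2,3-trimethoxy-5-pentylbenzene | CCCCCc1cc(OC)c(OC)c(OC)c1 | intermediate
10 | 2-bromo-4-(dibromoboryloxy)-6-pentyl-1,3,2-benzodioxaborole (not isolated) | CCCCCc1cc(OB(Br)Br)c2OB(Br)Oc2c1 | intermediate
11 | 5-pentylbenzene-1,2,3-triol | CCCCCc1cc(O)c(O)c(O)c1 | intermediate
12 | phenylboronic acid (template) | OB(O)c1ccccc1 | starting material
13 | 6-pentyl-2-phenyl-1,3,2-benzodioxaborol-4-ol (not isolated) | CCCCCc1cc(O)c2OB(c3ccccc3)Oc2c1 | intermediate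
14 | O-(2-hydroxy-4-methoxy-6-propylbenzoyl)-N,N'-dicyclohexylisourea (not isolated) | CCCc1cc(OC)cc(O)c1C(=O)OC(=NC1CCCCC1)NC1CCCCC1 | intermediate
15 | 6-pentyl-2-phenyl-1,3,2-benzodioxaborol-4-yl 2-hydroxy-4-methoxy-6-propylbenzoate (not isolated) | CCCCCc1cc(OC(=O)c2c(O)cc(OC)cc2CCC)c2OB(c3ccccc3)Oc2c1 | intermediate
16 | Peruvinide C (2,3-dihydroxy-5-pentylphenyl 2-hydroxy-4-methoxy-6-propylbenzoate, achiral) | CCCCCc1cc(O)c(O)c(OC(=O)c2c(O)cc(OC)cc2CCC)c1 | target

## Step count
- Total steps: 5.
- Longest linear sequence: 3 (steps 1, 2, 5 or steps 3, 4, 5).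

## Three steps most likely to fail

**Step 5 (proposed new step).**
- Risks: partial transfer of boron from 13 to the salicylic acid 6, slow attack of the hindered phenol so that 14 drifts to the N-acylurea, and acyl migration once the catechol is freed.
- Fallback, known chemistry, sets out from triol 11 (with acid 6) and comes back at 16.
- Heat 11 with dichlorodiphenylmethane (Ph2O, 170 °C). This ties two adjacent oxygens into the isolable ketal 6-pentyl-2,2-diphenyl-1,3-benzodioxol-4-ol F1.
- Esterify its single free OH with 6 (DCC, cat. DMAP, CH2Cl2) to give 6-pentyl-2,2-diphenyl-1,3-benzodioxol-4-yl 2-hydroxy-4-methoxy-6-propylbenzoate F2.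
- Remove the ketal by hydrogenolysis (H2, Pd/C, EtOAc–MeOH) to reach 16. This costs two more steps.

**Step 1.**
- Risks: incomplete dianion formation, and a second ethylation at the new benzylic CH2.
- Fallback sets out from iodoethane 2 and comes back at acid 4. It builds the side chain by olefination on an arene that carries no carboxyl group and brings in the carboxyl carbon afterwards.
- Quaternise PPh3 with 2 (PhMe, reflux) to ethyltriphenylphosphonium iodide F3.
- Run a Wittig reaction (KOtBu, THF, 0 °C) with bought 3,5-dimethoxybenzaldehyde F4 to give 1,3-dimethoxy-5-(prop-1-enyl)benzene F5. The E/Z mixture is of no consequence.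
- Hydrogenate (H2, Pd/C, EtOAc) to 1,3-dimethoxy-5-propylbenzene F6.
- Formylate under Vilsmeier–Haack conditions (POCl3, DMF) at the position para to one methoxy group and next to the propyl group, giving 2,4-dimethoxy-6-propylbenzaldehyde F7.
- Oxidise under Pinnick conditions (NaClO2, NaH2PO4, sulfamic acid) to 4.

**Step 2.**
- Risks: protodecarboxylation of the electron-rich free acid by the HCl/Lewis acid medium, and sluggish or unselective cleavage.
- Fallback sets out from 4 and comes back at 6. It moves the cleavage onto an ester, which cannot decarboxylate.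
- Methylate the carboxyl group (MeI, K2CO3, acetone) to methyl 2,4-dimethoxy-6-propylbenzoate F8.
- Cleave the ortho methoxy group with BCl3 (CH2Cl2, −78 → 0 °C) to methyl 2-hydroxy-4-methoxy-6-propylbenzoate F9.
- Saponify (KOH, aq. DMSO, 90 °C, then cold acidification) to 6.

## Further compounds
F1 | step 5 | 6-pentyl-2,2-diphenyl-1,3-benzodioxol-4-ol | CCCCCc1cc(O)c2OC(c3ccccc3)(c3ccccc3)Oc2c1
F2 | step 5 | 6-pentyl-2,2-diphenyl-1,3-benzodioxol-4-yl 2-hydroxy-4-methoxy-6-propylbenzoate | CCCCCc1cc(OC(=O)c2c(O)cc(OC)cc2CCC)c2OC(c3ccccc3)(c3ccccc3)Oc2c1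
F3 | step 1 | ethyltriphenylphosphonium iodide | CC[P+](c1ccccc1)(c1ccccc1)c1ccccc1.[I-]
F4 | step 1 | 3,5-dimethoxybenzaldehyde (bought) | COc1cc(C=O)cc(OC)c1
F5 | step 1 | 1,3-dimethoxy-5-(prop-1-enyl)benzene (E/Z mixture) | CC=Cc1cc(OC)cc(OC)c1
F6 | step 1 | 1,3-dimethoxy-5-propylbenzene | CCCc1cc(OC)cc(OC)c1
F7 | step 1 | 2,4-dimethoxy-6-propylbenzaldehyde | CCCc1cc(OC)cc(OC)c1C=O
F8 | step 2 | methyl 2,4-dimethoxy-6-propylbenzoate | CCCc1cc(OC)cc(OC)c1C(=O)OC
F9 | step 2 | methyl 2-hydroxy-4-methoxy-6-propylbenzoate | CCCc1cc(OC)cc(O)c1C(=O)OC
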